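## Retrosynthetic overview

1. The last operation is an unmasking. One flask removes the carbonyl-chelated 5-O-methyl group and three MOM groups from the fully substituted (2R,3R)-flavanonol.
2. Ring C is the only ring made; rings A and B are bought as arenes. The 2'-hydroxychalcone phenoxide closes O1–C2 by 6-endo oxa-Michael addition (the chalcone isomerase event). An enantiopure N-sulfonyloxaziridine then oxygenates the transient flavanone enolate at C3 in the same flask (the flavanone 3-hydroxylase event), so both stereocentres arise in one operation.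
3. The chalcone comes from a Claisen–Schmidt condensation of a hexasubstituted acetophenone with 4-methoxy-2,6-bis(MOM-oxy)benzaldehyde.
4. The acetophenone comes from 2',4'-dihydroxy-6'-methoxyacetophenone by C3-prenylation and then C5-geranylation. The purchased O-methyl group blocks the oxygen next to geranyl, so ring closure can only give the 8-prenyl/6-geranyl pattern.
5. The aldehyde comes from 5-methoxyresorcinol by MOM protection, directed lithiation and formylation.

Abbreviations: prenyl = 3-methylbut-2-enyl; geranyl = (2E)-3,7-dimethylocta-2,6-dienyl; MOM = methoxymethyl.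

Assumption: the facial preference of (+)-(8,8-dichlorocamphorylsulfonyl)oxaziridine is carried over from its behaviour with 1-tetralone and chroman-4-one enolates; if the first run gives the antipode, the equally available (−)-reagent is used and nothing else changes.

## Route

Step 1
Reactants: 1 2',4'-dihydroxy-6'-methoxyacetophenone; 2 prenyl bromide
Product: 3 1-(2,4-dihydroxy-6-methoxy-3-prenylphenyl)ethanone
Conditions: KOH (1.1 equiv), MeOH–H2O, 0 °C → rt
Reagents that add atoms: none
Why: This is a phenoxide C-alkylation (nuclear prenylation) in a protic medium that suppresses O-alkylation, and the carbon flanked by both phenolic oxygens (C3) is the most nucleophilic site, as in base-mediated alkylations of resacetophenones; no stereocentre is formed.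

Step 2
Reactants: 3 1-(2,4-dihydroxy-6-methoxy-3-prenylphenyl)ethanone; 4 geranyl bromide
Product: 5 1-(5-geranyl-2,4-dihydroxy-6-methoxy-3-prenylphenyl)ethanone
Conditions: KOH (1.1 equiv), MeOH–H2O, 0 °C → rt
Reagents that add atoms: none
Why: The same phenoxide C-alkylation now goes to the only ring C–H left (C5, ortho to the 4-oxide and para to the 2-oxide), rearomatisation makes it irreversible, and SN2 displacement at the primary allylic carbon keeps the E alkene.

Step 3
Reactants: 5 1-(5-geranyl-2,4-dihydroxy-6-methoxy-3-prenylphenyl)ethanone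
Product: 6 1-[5-geranyl-2-hydroxy-6-methoxy-4-(methoxymethoxy)-3-prenylphenyl]ethanone
Conditions: MOMCl (1.2 equiv), K2CO3, acetone, rt
Reagents that add atoms: chloromethyl methyl ether (MOMCl), COCCl
Why: In this Williamson-type O-alkylation the more acidic 4-OH reacts, while the 2-OH is held in a hydrogen bond to the acetyl carbonyl and stays free for the later ring closure.

Step 4
Reactants: 7 5-methoxyresorcinol
Product: 8 1-methoxy-3,5-bis(methoxymethoxy)benzene
Conditions: NaH (2.4 equiv), MOMCl (2.4 equiv), DMF, 0 °C → rt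
Reagents that add atoms: chloromethyl methyl ether (MOMCl), COCCl
Why: This is a routine double Williamson-type MOM protection of two unhindered phenoxides.

Step 5
Reactants: 8 1-methoxy-3,5-bis(methoxymethoxy)benzene
Product: 10 4-methoxy-2,6-bis(methoxymethoxy)benzaldehyde, via aryllithium 9 (not isolated)
Conditions: n-BuLi (1.1 equiv), THF, 0 °C; DMF, 0 °C → rt; H2O
Reagents that add atoms: N,N-dimethylformamide (DMF), CN(C)C=O
Why: In this directed ortho-metalation the site flanked by the two chelating OMOM groups is lithiated in preference to the OMOM/OMe sites, and DMF formylates the aryllithium.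

Step 6
Reactants: 6 1-[5-geranyl-2-hydroxy-6-methoxy-4-(methoxymethoxy)-3-prenylphenyl]ethanone; 10 4-methoxy-2,6-bis(methoxymethoxy)benzaldehyde
Product: 11 (E)-1-[5-geranyl-2-hydroxy-6-methoxy-4-(methoxymethoxy)-3-prenylphenyl]-3-[4-methoxy-2,6-bis(methoxymethoxy)phenyl]prop-2-en-1-one
Conditions: KOH (10 equiv), EtOH–H2O, rt → 40 °C
Reagents that add atoms: none
Why: This is a Claisen–Schmidt condensation with a non-enolisable aldehyde whose E1cB dehydration gives the E-enone; in excess base the product rests as the open phenoxide, and any flavanone formed on work-up is reopened to the same phenoxide in step 7.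

Step 7
Reactants: 11 (E)-1-[5-geranyl-2-hydroxy-6-methoxy-4-(methoxymethoxy)-3-prenylphenyl]-3-[4-methoxy-2,6-bis(methoxymethoxy)phenyl]prop-2-en-1-one
Product: 14 (2R,3R)-6-geranyl-3-hydroxy-5-methoxy-7-(methoxymethoxy)-2-[4-methoxy-2,6-bis(methoxymethoxy)phenyl]-8-prenylchroman-4-one, via chalcone sodium phenoxide 12 (not isolated), via (2S)-flavanone sodium enolate 13 (not isolated)
Conditions: NaN(SiMe3)2 (1.05 equiv), THF, −78 °C; (+)-(8,8-dichlorocamphorylsulfonyl)oxaziridine (1.5 equiv), −78 → 23 °C, 16 h; AcOH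
Reagents that add atoms: (+)-(8,8-dichlorocamphorylsulfonyl)oxaziridine, CC1(C)[C@@H]2CC[C@]13CS(=O)(=O)N4O[C@@]34C2(Cl)Cl
Why: Proposed new method: phenoxide 12 sits in a fast, uphill equilibrium (6-endo oxa-Michael addition and its E1cB reverse) with both enantiomers of the flavanone enolate, and only the enolate should be nucleophilic enough to attack the N-sulfonyloxaziridine (isolated trisubstituted alkenes, MOM acetals and the enone are inert to it), so the equilibrium is drained irreversibly under Curtin–Hammett control; O-transfer occurs anti to the bulky 2,6-disubstituted C2-aryl group (2,3-trans), and the camphor reagent, which attacks the corresponding enolate face of 1-tetralone and chroman-4-one enolates, consumes (2S)-enolate 13 faster, fixing C3 as R and C2 as R in a dynamic kinetic resolution in which the notorious ring-opening of flavanone enolates serves as the racemisation channel; the closest known reaction types are the non-epoxide cyclisation–enolate oxygenation pathway of the Algar–Flynn–Oyamada reaction and the Davis asymmetric enolate hydroxylation.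

Step 8
Reactants: 14 (2R,3R)-6-geranyl-3-hydroxy-5-methoxy-7-(methoxymethoxy)-2-[4-methoxy-2,6-bis(methoxymethoxy)phenyl]-8-prenylchroman-4-one
Product: 16 (2R,3R)-2-(2,6-dihydroxy-4-methoxyphenyl)-6-geranyl-3,5,7-trihydroxy-8-prenylchroman-4-one, via 5-hydroxy tris-MOM flavanonol 15 (not isolated)
Conditions: MgI2 (4 equiv), THF, 60 °C; then MeOH, 3 M aq HCl, 45 °C
Reagents that add atoms: none
Why: In this chelation-directed aryl methyl ether cleavage, magnesium held between C4=O and the peri 5-OMe activates only that methyl for SN2 attack by iodide (the 4'-OMe has no chelating neighbour; prenylated 5-methoxyflavanones are demethylated this way), acid-catalysed transacetalisation in methanol then removes the three MOM groups, C3 is not touched, and the labile C2 can only relax to the favoured 2,3-trans arrangement.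

## Compound list

1 | 2',4'-dihydroxy-6'-methoxyacetophenone | CC(=O)c1c(O)cc(O)cc1OC | starting material
2 | prenyl bromide (1-bromo-3-methylbut-2-ene) | CC(C)=CCBr | starting material
3 | 1-(2,4-dihydroxy-6-methoxy-3-prenylphenyl)ethanone | CC(=O)c1c(O)c(CC=C(C)C)c(O)cc1OC | intermediate
4 | geranyl bromide ((2E)-1-bromo-3,7-dimethylocta-2,6-diene) | CC(C)=CCC/C(C)=C/CBr | starting material
5 | 1-(5-geranyl-2,4-dihydroxy-6-methoxy-3-prenylphenyl)ethanone | CC(=O)c1c(O)c(CC=C(C)C)c(O)c(C/C=C(\C)CCC=C(C)C)c1OC | intermediate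
6 | 1-[5-geranyl-2-hydroxy-6-methoxy-4-(methoxymethoxy)-3-prenylphenyl]ethanone | CC(=O)c1c(O)c(CC=C(C)C)c(OCOC)c(C/C=C(\C)CCC=C(C)C)c1OC | intermediate
7 | 5-methoxyresorcinol (5-methoxybenzene-1,3-diol) | COc1cc(O)cc(O)c1 | starting material
8 | 1-methoxy-3,5-bis(methoxymethoxy)benzene | COc1cc(OCOC)cc(OCOC)c1 | intermediate
9 | [4-methoxy-2,6-bis(methoxymethoxy)phenyl]lithium (not isolated) | COc1cc(OCOC)c([Li])c(OCOC)c1 | intermediate
10 | 4-methoxy-2,6-bis(methoxymethoxy)benzaldehyde | COc1cc(OCOC)c(C=O)c(OCOC)c1 | intermediate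
11 | (E)-2'-hydroxychalcone: 1-[5-geranyl-2-hydroxy-6-methoxy-4-(methoxymethoxy)-3-prenylphenyl]-3-[4-methoxy-2,6-bis(methoxymethoxy)phenyl]prop-2-en-1-one | COc1cc(OCOC)c(/C=C/C(=O)c2c(O)c(CC=C(C)C)c(OCOC)c(C/C=C(\C)CCC=C(C)C)c2OC)c(OCOC)c1 | intermediate
12 | sodium 2'-phenoxide of chalcone 11 (not isolated) | COc1cc(OCOC)c(/C=C/C(=O)c2c([O-])c(CC=C(C)C)c(OCOC)c(C/C=C(\C)CCC=C(C)C)c2OC)c(OCOC)c1.[Na+] | intermediate
13 | sodium (2S)-6-geranyl-5-methoxy-7-(methoxymethoxy)-2-[4-methoxy-2,6-bis(methoxymethoxy)phenyl]-8-prenyl-2H-chromen-4-olate (flavanone enolate, not isolated) | COc1cc(OCOC)c([C@H]2Oc3c(CC=C(C)C)c(OCOC)c(C/C=C(\C)CCC=C(C)C)c(OC)c3C([O-])=C2)c(OCOC)c1.[Na+] | intermediate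
14 | (2R,3R)-6-geranyl-3-hydroxy-5-methoxy-7-(methoxymethoxy)-2-[4-methoxy-2,6-bis(methoxymethoxy)phenyl]-8-prenylchroman-4-one | COc1cc(OCOC)c([C@H]2Oc3c(CC=C(C)C)c(OCOC)c(C/C=C(\C)CCC=C(C)C)c(OC)c3C(=O)[C@@H]2O)c(OCOC)c1 | intermediate
15 | (2R,3R)-6-geranyl-3,5-dihydroxy-7-(methoxymethoxy)-2-[4-methoxy-2,6-bis(methoxymethoxy)phenyl]-8-prenylchroman-4-one (present as its magnesium chelate, not isolated) | COc1cc(OCOC)c([C@H]2Oc3c(CC=C(C)C)c(OCOC)c(C/C=C(\C)CCC=C(C)C)c(O)c3C(=O)[C@@H]2O)c(OCOC)c1 | intermediate
16 | CNP0304077.2, (2R,3R)-2-(2,6-dihydroxy-4-methoxyphenyl)-6-[(2E)-3,7-dimethylocta-2,6-dienyl]-3,5,7-trihydroxy-8-(3-methylbut-2-enyl)chroman-4-one | COc1cc(O)c([C@H]2Oc3c(CC=C(C)C)c(O)c(C/C=C(\C)CCC=C(C)C)c(O)c3C(=O)[C@@H]2O)c(O)c1 | target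

## Step count

Total step count: 8.
Longest linear sequence: 6 (1 → 3 → 5 → 6 → 11 → 14 → 16).

## Steps most likely to fail

**Step 7.** The enolate is only a trace component of the equilibrium, so its interception may be slow. The abundant phenoxide 12 may be hydroxylated with dearomatisation instead. The level of reagent control on a trisubstituted, C2-substituted enolate is untested. The fallback sets out from 11 and comes back at 14.
- The free phenol is capped (NaH, MOMCl, DMF) to give 2'-O-MOM chalcone F1.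
- A nucleophilic Juliá–Colonna epoxidation (poly-L-leucine, urea·H2O2, DBU, THF) touches only the enone and gives (αR,βS)-epoxychalcone F2.
- MgBr2·OEt2 in CH2Cl2 removes the carbonyl-chelated 2'-O-MOM group. The freed phenol opens the epoxide at the strongly stabilised benzylic carbon with inversion (6-endo), while the Cα–O bond is kept as the 3R carbinol. This delivers 14.

**Step 2.** O-Geranylation and ipso attack at the prenyl-bearing C3 (dearomatisation) compete with attack at C5. The fallback sets out from 3 (with 4) and comes back at 5.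
- The non-chelated 4-OH is deliberately O-alkylated (K2CO3, acetone, reflux) to give 4-O-geranyl ether F3.
- A Lewis-acid-induced [1,3] O-to-C shift (Bi(OTf)3, 5 mol %, CH2Cl2, −20 °C) passes through a tight allyl cation/phenoxide pair. It returns the unrearranged E-geranyl group to the only free ortho carbon, C5.

**Step 8.** The 3-OH/4-C=O chelate may divert magnesium from the 5-OMe. Free ortho-phenols may also add to the prenyl and geranyl alkenes in the acidic stage. The fallback sets out from 14 and comes back at 16.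
- The MOM groups are removed first and alone (3 M HCl, MeOH, 45 °C) to give 5-O-methyl flavanonol F4.
- The three phenols are masked (Ac2O, 3.3 equiv, Et3N, CH2Cl2, 0 °C) as phenolic triacetate F5, so no phenol can cyclise onto an alkene.
- BCl3 (CH2Cl2, −78 °C) cleaves the peri methyl ether at low temperature to give 5-hydroxy triacetate F6.
- Neutral methanolysis of the aryl acetates (NH4OAc, MeOH–H2O, rt) gives 16.

## Further compounds

F1 | step 7 | 2'-O-MOM chalcone: (E)-1-[3-geranyl-2-methoxy-4,6-bis(methoxymethoxy)-5-prenylphenyl]-3-[4-methoxy-2,6-bis(methoxymethoxy)phenyl]prop-2-en-1-one | COc1cc(OCOC)c(/C=C/C(=O)c2c(OCOC)c(CC=C(C)C)c(OCOC)c(C/C=C(\C)CCC=C(C)C)c2OC)c(OCOC)c1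
F2 | step 7 | (αR,βS)-epoxychalcone: [3-geranyl-2-methoxy-4,6-bis(methoxymethoxy)-5-prenylphenyl]{(2R,3S)-3-[4-methoxy-2,6-bis(methoxymethoxy)phenyl]oxiran-2-yl}methanone | COc1c(C/C=C(\C)CCC=C(C)C)c(OCOC)c(CC=C(C)C)c(OCOC)c1C(=O)[C@@H]1O[C@H]1c1c(OCOC)cc(OC)cc1OCOC
F3 | step 2 | 4-O-geranyl ether: 1-[4-(geranyloxy)-2-hydroxy-6-methoxy-3-prenylphenyl]ethanone | CC(=O)c1c(O)c(CC=C(C)C)c(OC/C=C(\C)CCC=C(C)C)cc1OC
F4 | step 8 | 5-O-methyl flavanonol: (2R,3R)-2-(2,6-dihydroxy-4-methoxyphenyl)-6-geranyl-3,7-dihydroxy-5-methoxy-8-prenylchroman-4-one | COc1cc(O)c([C@H]2Oc3c(CC=C(C)C)c(O)c(C/C=C(\C)CCC=C(C)C)c(OC)c3C(=O)[C@@H]2O)c(O)c1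
F5 | step 8 | phenolic triacetate: (2R,3R)-7-acetoxy-2-(2,6-diacetoxy-4-methoxyphenyl)-6-geranyl-3-hydroxy-5-methoxy-8-prenylchroman-4-one | COc1cc(OC(C)=O)c([C@H]2Oc3c(CC=C(C)C)c(OC(C)=O)c(C/C=C(\C)CCC=C(C)C)c(OC)c3C(=O)[C@@H]2O)c(OC(C)=O)c1
F6 | step 8 | 5-hydroxy triacetate: (2R,3R)-7-acetoxy-2-(2,6-diacetoxy-4-methoxyphenyl)-6-geranyl-3,5-dihydroxy-8-prenylchroman-4-one | COc1cc(OC(C)=O)c([C@H]2Oc3c(CC=C(C)C)c(OC(C)=O)c(C/C=C(\C)CCC=C(C)C)c(O)c3C(=O)[C@@H]2O)c(OC(C)=O)c1
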